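The vessel is a closed, stirred flask: a solid substrate dissolves slowly, meets reagent fed by a held gas, and the target drifts on into its isomer.

    solid substrate ⇌ dissolved substrate, rate k1*(cs1 - [dissolved substrate]) while solid is left; crystals form when [dissolved substrate] > cs1 (cs1 = 0.12 M, k1 = 0.018 h⁻¹)
    dissolved substrate + reagent → target (k2 = 5.3 M⁻¹ h⁻¹)
    target ⇌ isomer of the product (K3 = 2.0, k3 = 0.0024 h⁻¹)
    reagent ⇌ dormant form (K4 = 100, k4 = 0.43 h⁻¹)
    gas ⇌ reagent, rate k5*(csat - [reagent]) (k5 = 21 h⁻¹, csat = 20 mM)

solid substrate 0.24 M; gas 20 mM (held); time 10 d

- given per volume of solution although it is solid: solid substrate
- at the start none of reagent is dissolved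
- at the start none of the solid substrate is in solution
- run time (flask): 10 d

* how much target there is at 10 d, in percent of the solid substrate charged
* the change that raises the amount of target at 10 d, in percent of the solid substrate charged most ("none" if none brings more than 2 percentage points) (eta / epsilon / alpha / theta / none)
* amount of target at 10 d, in percent of the solid substrate charged, after epsilon

- eta: doubling the dissolution coefficient of step 1, all else as stated
- epsilon: doubling the transfer coefficient of step 5, all else as stated
- alpha: doubling the saturation concentration of gas, all else as stated
- theta: doubling the solubility in step 1, all else as stated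

- I count turnovers of the drift. Target and isomer relax towards each other at 0.00360 h⁻¹, the forward and return constants added, and this relaxation rate times a batch's age gives its turnovers. The target share kept is then 33.3 % plus a part of 66.7 % that shrinks as e to the minus turnovers.
- Transfer from the gas outruns the loss to the dormant form, so I hold c(reagent) near 20 mM, which makes the reaction pseudo-first-order at 0.106 h⁻¹.
- Floor: dissolution cannot beat 0.00216 M h⁻¹, so the mean age is at most 184 h, or 0.664 turnovers, and the share is at least 67.7 %.
- Ceiling: the steady pace is 0.00185 M h⁻¹, so the solid lasts 130 h. Letting the whole charge wait that long, generously, gives 78.2 %.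
- Tightened: the remaining 11.7 reaction turnovers clear the dissolved substrate, so target and isomer hold the charge. Mean birth falls at half the life of the solid plus a lag of 8.06 h, giving an age of 167 h, 0.601 turnovers and 69.9 %. The spread of ages lifts this a little.
- Eta, alpha and theta raise the pace and age the target, and epsilon leaves c(reagent) nearly where it stands, so I commit to none.
- The forecast gives 70.2 %, within 68.5 % to 72 %, 70.1 % after epsilon, and none: “Every change only speeds formation, allowing more isomerisation, so none raises target.” Its value lies inside my bracket and just above my tightened figure.
- The flask gives 70.3 %, 70.3 % after epsilon, and none; at 10.0 d the isomer holds 29.7 %. With 0.096 M of solid substrate the pace gives a mean age of 206 h, so 0.741 turnovers and a share of 65.1 %; that neighbour flask holds 65.2 %.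

The rate constants come from no measurement, and the outcome is calculated.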